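**Plan**

- Locants follow the acid chain: C1 carboxyl, C2 (CH–CH3), then the ring O–O/C3 (CH)/C4/C5/C6 (quaternary, CH3), and C7 onward the homofarnesyl chain.
- Retrosynthetic cuts, in order: (a) C1 acid to a silyl-protected primary alcohol; (b) the ring bond from the distal peroxide oxygen to C6, which opens the 1,2-dioxane to an acyclic (3S)-hydroperoxide with a (5Z)-C5=C6 alkene (iodine on C5 is the removable helper); (c) C3–OO, by invertive perhydrolysis of a sulfonate; (d) C4–C5, giving epoxide fragment A and Z-alkenyl iodide fragment B; (e) C6–C7, by carbocupration of propyne.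
- Forward order: fragment A (steps 1–4) and fragment B (steps 5–8) are joined at C4–C5 (step 9), the hydroperoxide is installed (steps 10–11), the only ring is closed (step 12), then iodine is removed and C1 is oxidised (steps 13–15).
- Enabling feature: ring atoms C4, C5 and C6 with the C6 methyl are the head of a polyprenyl unit. The open-chain precursor therefore carries a trisubstituted C5=C6 alkene homoallylic to the peroxy carbon C3, and its tertiary end C6 is the atom the distal oxygen must reach (6-endo, Markovnikov).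
- Stereochemistry: C2 and C3 come from one auxiliary-controlled syn-aldol (C3 is inverted when the peroxide is introduced). C6 is relayed from C3 in the ring closure, through a chair with the C3 substituent equatorial and anti addition to the Z-alkene. The E-alkenes are bought with farnesyl bromide; the Z-alkene comes from syn-carbocupration.

Key step: step 12

Remark: anhydrous chloroacetaldehyde 2 is taken to be obtained by drying and distilling the commercial aqueous solution; organometallic intermediates are drawn as monomers without their ligands.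

**Route**

Step 1
Reactants: 1 (4S)-4-benzyl-3-propanoyl-1,3-oxazolidin-2-one; 2 chloroacetaldehyde
Product: 4 (4S)-4-benzyl-3-[(2S,3S)-4-chloro-3-hydroxy-2-methylbutanoyl]-1,3-oxazolidin-2-one, via Z-boron enolate 3 (not isolated)
Conditions: Bu2BOTf, iPr2NEt, CH2Cl2, 0 °C; then 2, −78 → 0 °C; work-up pH 7 buffer, MeOH, 30% H2O2, 0 °C
Reagents that add atoms: none
Why: Evans syn-aldol: the Z-boron enolate 3 should add to the aldehyde through a Zimmerman–Traxler chair on the face away from the benzyl group, setting C2 (S) and the carbinol carbon (S) as the syn pair.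

Step 2
Reactants: 4 (4S)-4-benzyl-3-[(2S,3S)-4-chloro-3-hydroxy-2-methylbutanoyl]-1,3-oxazolidin-2-one
Product: 5 (2R,3S)-4-chloro-2-methylbutane-1,3-diol
Conditions: LiBH4, MeOH (1 equiv), Et2O, 0 °C
Reagents that add atoms: none
Why: Reductive removal of the Evans auxiliary: LiBH4 attacks the exocyclic imide carbonyl and should deliver the primary alcohol at 0 °C without touching either stereocentre or the primary chloride.

Step 3
Reactants: 5 (2R,3S)-4-chloro-2-methylbutane-1,3-diol
Product: 6 (2S,3R)-1-chloro-3-methyl-4-[(triisopropylsilyl)oxy]butan-2-ol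
Conditions: iPr3SiCl, imidazole, DMF, 0 °C
Reagents that add atoms: triisopropylsilyl chloride, CC(C)[Si](Cl)(C(C)C)C(C)C
Why: Silyl ether formation: the bulky silyl chloride should react only at the primary hydroxyl, leaving the secondary one for the epoxide closure.

Step 4
Reactants: 6 (2S,3R)-1-chloro-3-methyl-4-[(triisopropylsilyl)oxy]butan-2-ol
Product: 7 triisopropyl{(2R)-2-[(2S)-oxiran-2-yl]propoxy}silane (fragment A)
Conditions: K2CO3, MeOH, 0 → 20 °C
Reagents that add atoms: none
Why: Intramolecular Williamson etherification (3-exo-tet) of the chlorohydrin: the C–O bond at the stereocentre is not broken, so the epoxide carbon keeps its configuration.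

Step 5
Reactants: 8 (2E,6E)-farnesyl bromide; 9 (chloromethyl)(isopropoxy)dimethylsilane
Product: 11 isopropoxydimethyl[(3E,7E)-4,8,12-trimethyltrideca-3,7,11-trien-1-yl]silane, via silylmethyl Grignard reagent 10 (not isolated)
Conditions: 9, Mg, THF, 40 °C; then 8, CuI (5 mol %), THF, 0 °C
Reagents that add atoms: none
Why: Copper-catalysed Grignard coupling with a primary allylic bromide, using the silylmethyl Grignard reagent as a hydroxymethyl anion equivalent: attack should occur at the unhindered CH2 terminus because the other allyl terminus is fully substituted, with the E geometry untouched.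

Step 6
Reactants: 11 isopropoxydimethyl[(3E,7E)-4,8,12-trimethyltrideca-3,7,11-trien-1-yl]silane
Product: 12 (3E,7E)-homofarnesol [(3E,7E)-4,8,12-trimethyltrideca-3,7,11-trien-1-ol]
Conditions: 30% H2O2, KF, KHCO3, THF/MeOH, 20 °C
Reagents that add atoms: hydrogen peroxide, OO
Why: Tamao–Fleming oxidation: the fluoride-activated alkoxysilane binds hydroperoxide and the carbon migrates from silicon to oxygen, while isolated trisubstituted alkenes are inert to buffered H2O2.

Step 7
Reactants: 12 (3E,7E)-homofarnesol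
Product: 13 (3E,7E)-homofarnesyl bromide [(3E,7E)-1-bromo-4,8,12-trimethyltrideca-3,7,11-triene]
Conditions: CBr4, PPh3, CH2Cl2, 0 °C
Reagents that add atoms: carbon tetrabromide, BrC(Br)(Br)Br
Why: Appel bromination: SN2 displacement of the alkoxyphosphonium at a primary carbon under neutral conditions that spare the alkenes.

Step 8
Reactants: 13 (3E,7E)-homofarnesyl bromide; 14 propyne
Product: 18 (1Z,5E,9E)-1-iodo-2,6,10,14-tetramethylpentadeca-1,5,9,13-tetraene (fragment B), via homofarnesylmagnesium bromide 15 (not isolated), via homofarnesylcopper 16 (not isolated), via Z-alkenylcopper 17 (not isolated)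
Conditions: Mg, Et2O, reflux; CuBr·SMe2, Et2O/Me2S, −45 °C; propyne (excess), −25 °C; I2, Et2O, −50 → 0 °C
Reagents that add atoms: iodine, II
Why: Normant carbocupration: the alkylcopper should add syn across propyne with copper on the terminal carbon, so that chain and copper are cis, and iodinolysis with retention gives the Z-iodide whose geometry later fixes C6.

Step 9
Reactants: 18 (1Z,5E,9E)-1-iodo-2,6,10,14-tetramethylpentadeca-1,5,9,13-tetraene; 7 triisopropyl{(2R)-2-[(2S)-oxiran-2-yl]propoxy}silane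
Product: 20 (2R,3R,5Z,9E,13E)-2,6,10,14,18-pentamethyl-1-[(triisopropylsilyl)oxy]nonadeca-5,9,13,17-tetraen-3-ol, via Z-alkenyllithium 19 (not isolated)
Conditions: 18, t-BuLi (2 equiv), Et2O, −78 °C; then 7, BF3·OEt2, THF, −78 °C
Reagents that add atoms: none
Why: Iodine–lithium exchange with retention of alkene geometry followed by BF3-assisted SN2 opening of the terminal epoxide at its CH2 carbon, which forms C4–C5 and leaves the carbinol stereocentre untouched.

Step 10
Reactants: 20 (2R,3R,5Z,9E,13E)-2,6,10,14,18-pentamethyl-1-[(triisopropylsilyl)oxy]nonadeca-5,9,13,17-tetraen-3-ol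
Product: 21 (2R,3R,5Z,9E,13E)-2,6,10,14,18-pentamethyl-1-[(triisopropylsilyl)oxy]nonadeca-5,9,13,17-tetraen-3-yl methanesulfonate
Conditions: MsCl, Et3N, CH2Cl2, −10 °C
Reagents that add atoms: methanesulfonyl chloride, CS(=O)(=O)Cl
Why: Sulfonylation of the secondary alcohol without change at C3, turning it into a leaving group.

Step 11
Reactants: 21 (2R,3R,5Z,9E,13E)-2,6,10,14,18-pentamethyl-1-[(triisopropylsilyl)oxy]nonadeca-5,9,13,17-tetraen-3-yl methanesulfonate
Product: 22 triisopropyl{[(2R,3S,5Z,9E,13E)-3-hydroperoxy-2,6,10,14,18-pentamethylnonadeca-5,9,13,17-tetraen-1-yl]oxy}silane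
Conditions: 50% aq. H2O2 (large excess), KOH, MeOH/THF, 0 → 20 °C
Reagents that add atoms: hydrogen peroxide, OO
Why: SN2 perhydrolysis of a secondary alkyl sulfonate: the hydroperoxide anion, a strong alpha-effect nucleophile and weak base, should displace mesylate with inversion to give the (3S)-hydroperoxide, the known entry to secondary alkenyl hydroperoxides.

Step 12
Reactants: 22 triisopropyl{[(2R,3S,5Z,9E,13E)-3-hydroperoxy-2,6,10,14,18-pentamethylnonadeca-5,9,13,17-tetraen-1-yl]oxy}silane
Product: 23 {(2R)-2-[(3S,5S,6S)-5-iodo-6-methyl-6-[(3E,7E)-4,8,12-trimethyltrideca-3,7,11-trien-1-yl]-1,2-dioxan-3-yl]propoxy}triisopropylsilane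
Conditions: N-iodosuccinimide, CH2Cl2, −40 → 0 °C, dark
Reagents that add atoms: N-iodosuccinimide, O=C1CCC(=O)N1I
Why: N-iodosuccinimide transfers iodonium reversibly to the alkenes, but only the C5=C6 iodonium has an internal nucleophile, and the distal oxygen of the C3 hydroperoxide opens it at the tertiary carbon C6 (Markovnikov) in a 6-endo-trig closure that forms the O–C6 bond and the 1,2-dioxane ring. The closest known reaction type is the halo- or mercuri-cyclisation of unsaturated hydroperoxides to cyclic peroxides, together with 6-endo haloetherification of trisubstituted alkenes. Addition is anti and stereospecific, so the Z geometry fixes C5 relative to C6: the chain carbon C7, cis to C4 on the alkene, must become axial on C6 while the C6 methyl and the C5 iodine become equatorial. The new quaternary stereocentre C6 is controlled relative to C3 by a chair transition state in which the bulky C3 substituent is equatorial, which should lead to the (3S,5S,6S) product with the C3 and C6 chains cis, whereas closure on the other alkene face would need both chains axial. The step needs regioselectivity (6-endo over 5-exo, secured by the cation-stabilising tertiary C6), chemoselectivity among four trisubstituted alkenes (secured by intramolecular capture) and facial selectivity (secured by the equatorial preference at C3). The C5 iodine is a helper that step 13 removes.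

Step 13
Reactants: 23 {(2R)-2-[(3S,5S,6S)-5-iodo-6-methyl-6-[(3E,7E)-4,8,12-trimethyltrideca-3,7,11-trien-1-yl]-1,2-dioxan-3-yl]propoxy}triisopropylsilane
Product: 24 {(2R)-2-[(3S,6S)-6-methyl-6-[(3E,7E)-4,8,12-trimethyltrideca-3,7,11-trien-1-yl]-1,2-dioxan-3-yl]propoxy}triisopropylsilane
Conditions: Bu3SnH (excess, about 2 M), Et3B (cat.), trace air, toluene, −78 °C
Reagents that add atoms: none
Why: Radical-chain hydrodeiodination: the secondary C5 radical is trapped by tin hydride, and high hydride concentration at low temperature should outrun both 5-exo cyclisation onto the C9=C10 alkene and epoxide-forming attack on the ring O–O bond, for which the endocyclic radical is poorly aligned; C5 becomes CH2, so no stereocentre is at stake.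

Step 14
Reactants: 24 {(2R)-2-[(3S,6S)-6-methyl-6-[(3E,7E)-4,8,12-trimethyltrideca-3,7,11-trien-1-yl]-1,2-dioxan-3-yl]propoxy}triisopropylsilane
Product: 25 (2R)-2-[(3S,6S)-6-methyl-6-[(3E,7E)-4,8,12-trimethyltrideca-3,7,11-trien-1-yl]-1,2-dioxan-3-yl]propan-1-ol
Conditions: Bu4NF, AcOH (1:1), THF, 0 → 20 °C
Reagents that add atoms: none
Why: Fluoride-induced desilylation, buffered with acetic acid so that no alkoxide-triggered fragmentation of the peroxide can start.

Step 15
Reactants: 25 (2R)-2-[(3S,6S)-6-methyl-6-[(3E,7E)-4,8,12-trimethyltrideca-3,7,11-trien-1-yl]-1,2-dioxan-3-yl]propan-1-ol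
Product: 27 (2S)-2-[(3S,6S)-6-methyl-6-[(3E,7E)-4,8,12-trimethyltrideca-3,7,11-trien-1-yl]-1,2-dioxan-3-yl]propanoic acid (CNP0179915.1), via aldehyde 26 (not isolated)
Conditions: TEMPO (cat.), PhI(OAc)2, MeCN/H2O, 20 °C
Reagents that add atoms: water, O
Why: Oxoammonium (TEMPO) oxidation with PhI(OAc)2 as terminal oxidant: the primary alcohol goes through aldehyde 26 and its hydrate to the acid under near-neutral conditions that should spare the peroxide, the trisubstituted alkenes and the C2 stereocentre.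

**Compound list**

1 | (4S)-4-benzyl-3-propanoyl-1,3-oxazolidin-2-one | CCC(=O)N1C(=O)OC[C@@H]1Cc1ccccc1 | starting material
2 | chloroacetaldehyde | ClCC=O | starting material
3 | Z-dibutylboron enolate of 1 | C/C=C(\OB(CCCC)CCCC)N1C(=O)OC[C@@H]1Cc1ccccc1 | intermediate
4 | (4S)-4-benzyl-3-[(2S,3S)-4-chloro-3-hydroxy-2-methylbutanoyl]-1,3-oxazolidin-2-one | ClC[C@@H](O)[C@H](C)C(=O)N1C(=O)OC[C@@H]1Cc1ccccc1 | intermediate
5 | (2R,3S)-4-chloro-2-methylbutane-1,3-diol | ClC[C@@H](O)[C@H](C)CO | intermediate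
6 | (2S,3R)-1-chloro-3-methyl-4-[(triisopropylsilyl)oxy]butan-2-ol | ClC[C@@H](O)[C@H](C)CO[Si](C(C)C)(C(C)C)C(C)C | intermediate
7 | triisopropyl{(2R)-2-[(2S)-oxiran-2-yl]propoxy}silane | C1O[C@H]1[C@H](C)CO[Si](C(C)C)(C(C)C)C(C)C | intermediate
8 | (2E,6E)-farnesyl bromide | CC(C)=CCC/C(C)=C/CC/C(C)=C/CBr | starting material
9 | (chloromethyl)(isopropoxy)dimethylsilane | ClC[Si](C)(C)OC(C)C | starting material
10 | [(isopropoxydimethylsilyl)methyl]magnesium chloride | Cl[Mg]C[Si](C)(C)OC(C)C | intermediate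
11 | isopropoxydimethyl[(3E,7E)-4,8,12-trimethyltrideca-3,7,11-trien-1-yl]silane | CC(C)=CCC/C(C)=C/CC/C(C)=C/CC[Si](C)(C)OC(C)C | intermediate
12 | (3E,7E)-homofarnesol | CC(C)=CCC/C(C)=C/CC/C(C)=C/CCO | intermediate
13 | (3E,7E)-homofarnesyl bromide | CC(C)=CCC/C(C)=C/CC/C(C)=C/CCBr | intermediate
14 | propyne | CC#C | starting material
15 | (3E,7E)-homofarnesylmagnesium bromide | CC(C)=CCC/C(C)=C/CC/C(C)=C/CC[Mg]Br | intermediate
16 | (3E,7E)-homofarnesylcopper | CC(C)=CCC/C(C)=C/CC/C(C)=C/CC[Cu] | intermediate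
17 | [(1Z,5E,9E)-2,6,10,14-tetramethylpentadeca-1,5,9,13-tetraen-1-yl]copper | CC(C)=CCC/C(C)=C/CC/C(C)=C/CC/C(C)=C\[Cu] | intermediate
18 | (1Z,5E,9E)-1-iodo-2,6,10,14-tetramethylpentadeca-1,5,9,13-tetraene | CC(C)=CCC/C(C)=C/CC/C(C)=C/CC/C(C)=C\I | intermediate
19 | [(1Z,5E,9E)-2,6,10,14-tetramethylpentadeca-1,5,9,13-tetraen-1-yl]lithium | CC(C)=CCC/C(C)=C/CC/C(C)=C/CC/C(C)=C\[Li] | intermediate
20 | (2R,3R,5Z,9E,13E)-2,6,10,14,18-pentamethyl-1-[(triisopropylsilyl)oxy]nonadeca-5,9,13,17-tetraen-3-ol | CC(C)=CCC/C(C)=C/CC/C(C)=C/CC/C(C)=C\C[C@@H](O)[C@H](C)CO[Si](C(C)C)(C(C)C)C(C)C | intermediate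
21 | (2R,3R,5Z,9E,13E)-2,6,10,14,18-pentamethyl-1-[(triisopropylsilyl)oxy]nonadeca-5,9,13,17-tetraen-3-yl methanesulfonate | CC(C)=CCC/C(C)=C/CC/C(C)=C/CC/C(C)=C\C[C@@H](OS(C)(=O)=O)[C@H](C)CO[Si](C(C)C)(C(C)C)C(C)C | intermediate
22 | triisopropyl{[(2R,3S,5Z,9E,13E)-3-hydroperoxy-2,6,10,14,18-pentamethylnonadeca-5,9,13,17-tetraen-1-yl]oxy}silane | CC(C)=CCC/C(C)=C/CC/C(C)=C/CC/C(C)=C\C[C@H](OO)[C@H](C)CO[Si](C(C)C)(C(C)C)C(C)C | intermediate
23 | {(2R)-2-[(3S,5S,6S)-5-iodo-6-methyl-6-[(3E,7E)-4,8,12-trimethyltrideca-3,7,11-trien-1-yl]-1,2-dioxan-3-yl]propoxy}triisopropylsilane | CC(C)=CCC/C(C)=C/CC/C(C)=C/CC[C@@]1(C)[C@@H](I)C[C@@H]([C@H](C)CO[Si](C(C)C)(C(C)C)C(C)C)OO1 | intermediate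
24 | {(2R)-2-[(3S,6S)-6-methyl-6-[(3E,7E)-4,8,12-trimethyltrideca-3,7,11-trien-1-yl]-1,2-dioxan-3-yl]propoxy}triisopropylsilane | CC(C)=CCC/C(C)=C/CC/C(C)=C/CC[C@@]1(C)CC[C@@H]([C@H](C)CO[Si](C(C)C)(C(C)C)C(C)C)OO1 | intermediate
25 | (2R)-2-[(3S,6S)-6-methyl-6-[(3E,7E)-4,8,12-trimethyltrideca-3,7,11-trien-1-yl]-1,2-dioxan-3-yl]propan-1-ol | CC(C)=CCC/C(C)=C/CC/C(C)=C/CC[C@@]1(C)CC[C@@H]([C@H](C)CO)OO1 | intermediate
26 | (2S)-2-[(3S,6S)-6-methyl-6-[(3E,7E)-4,8,12-trimethyltrideca-3,7,11-trien-1-yl]-1,2-dioxan-3-yl]propanal | CC(C)=CCC/C(C)=C/CC/C(C)=C/CC[C@@]1(C)CC[C@@H]([C@H](C)C=O)OO1 | intermediate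
27 | (2S)-2-[(3S,6S)-6-methyl-6-[(3E,7E)-4,8,12-trimethyltrideca-3,7,11-trien-1-yl]-1,2-dioxan-3-yl]propanoic acid | CC(C)=CCC/C(C)=C/CC/C(C)=C/CC[C@@]1(C)CC[C@@H]([C@H](C)C(=O)O)OO1 | target

**Step count and risks**

Total steps: 15. Longest linear sequence: 11 steps (steps 5–8 then 9–15; equally steps 1–4 then 9–15).

Steps most likely to fail:

1. Step 11. What may go wrong: base-induced E2 elimination of the alpha-branched secondary mesylate toward the conjugated 3,5-diene, and slow substitution. The fallback sets out from alcohol 20. Triflation (Tf2O, 2,6-lutidine, CH2Cl2, −78 °C) gives the far more reactive secondary triflate F1, which is used cold. It alkylates the potassium salt of 2-methoxypropan-2-yl hydroperoxide, a mono-protected hydrogen peroxide (KOtBu, THF, −78 → 0 °C), with inversion to give the peroxyketal F2. Mild hydrolysis of the ketal (AcOH/THF/H2O, 20 °C) frees the hydroperoxide, and the fallback comes back to the route at compound 22.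

2. Step 12. What may go wrong: closure through the competing transition state with the C3 side chain axial (or a twist-boat), which gives the C6 epimer, and 5-exo attack at C5. The fallback replaces face-selective iodonium capture by a stereospecific epoxide opening and sets out from alcohol 20. Hydroxyl-directed epoxidation (VO(acac)2 cat., t-BuOOH, toluene, 0 °C) should touch only the homoallylic C5=C6 alkene and, through a chair-like vanadate transition state, place the epoxide oxygen syn to the C3 hydroxyl, giving the epoxy alcohol F3. Mesylation (MsCl, Et3N, CH2Cl2) gives the epoxy mesylate F4. Displacement with the caesium salt of 2-methoxypropan-2-yl hydroperoxide (CsOH, DMF, 0 → 20 °C) gives with inversion the epoxy peroxyketal F5, whose masked peroxide cannot open the epoxide under base. Camphorsulfonic acid in wet CH2Cl2 (0 °C) unmasks the epoxy hydroperoxide F6, which is not isolated and opens the protonated epoxide at the tertiary carbon C6 with inversion (6-endo) to give the 5-hydroxy-1,2-dioxane F7; C6 is then set by stereospecific substitution. Barton–McCombie deoxygenation (1,1'-thiocarbonyldiimidazole, DMAP, CH2Cl2, then Bu3SnH, Et3B, trace air, toluene, 20 °C) through the imidazolyl thiocarbonate F8 removes the C5 oxygen, and the fallback comes back to the route at compound 24.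

3. Step 13. What may go wrong: the C5 radical cyclising 5-exo onto the C9=C10 alkene, or attacking the O–O bond, before hydrogen transfer. The fallback removes the helper without a carbon radical and sets out from hydroperoxide 22. Selenocyclisation (N-(phenylseleno)phthalimide, camphorsulfonic acid cat., CH2Cl2, 0 °C) should close the same ring in the same anti, 6-endo sense to give the C5 phenylselenide F9. Oxidation (30% H2O2, pyridine, CH2Cl2, 0 °C) gives the selenoxide F10, which is not isolated and undergoes syn-elimination toward C4, since C6 carries no hydrogen, to give the 3,6-dihydro-1,2-dioxine F11. Diimide (KO2CN=NCO2K, AcOH, MeOH/CH2Cl2, 0 °C) should saturate the cis-disubstituted ring alkene in preference to the trisubstituted chain alkenes without touching the O–O bond, and the fallback comes back to the route at compound 24.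

**Further compounds**

F1 | step 11 | (2R,3R,5Z,9E,13E)-2,6,10,14,18-pentamethyl-1-[(triisopropylsilyl)oxy]nonadeca-5,9,13,17-tetraen-3-yl trifluoromethanesulfonate | CC(C)=CCC/C(C)=C/CC/C(C)=C/CC/C(C)=C\C[C@@H](OS(=O)(=O)C(F)(F)F)[C@H](C)CO[Si](C(C)C)(C(C)C)C(C)C
F2 | step 11 | triisopropyl{[(2R,3S,5Z,9E,13E)-3-[(2-methoxypropan-2-yl)peroxy]-2,6,10,14,18-pentamethylnonadeca-5,9,13,17-tetraen-1-yl]oxy}silane | CC(C)=CCC/C(C)=C/CC/C(C)=C/CC/C(C)=C\C[C@H](OOC(C)(C)OC)[C@H](C)CO[Si](C(C)C)(C(C)C)C(C)C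
F3 | step 12 | (2R,3R,5S,6R,9E,13E)-5,6-epoxy-2,6,10,14,18-pentamethyl-1-[(triisopropylsilyl)oxy]nonadeca-9,13,17-trien-3-ol | CC(C)=CCC/C(C)=C/CC/C(C)=C/CC[C@@]1(C)O[C@H]1C[C@@H](O)[C@H](C)CO[Si](C(C)C)(C(C)C)C(C)C
F4 | step 12 | (2R,3R,5S,6R,9E,13E)-5,6-epoxy-2,6,10,14,18-pentamethyl-1-[(triisopropylsilyl)oxy]nonadeca-9,13,17-trien-3-yl methanesulfonate | CC(C)=CCC/C(C)=C/CC/C(C)=C/CC[C@@]1(C)O[C@H]1C[C@@H](OS(C)(=O)=O)[C@H](C)CO[Si](C(C)C)(C(C)C)C(C)C
F5 | step 12 | triisopropyl{[(2R,3S,5S,6R,9E,13E)-5,6-epoxy-3-[(2-methoxypropan-2-yl)peroxy]-2,6,10,14,18-pentamethylnonadeca-9,13,17-trien-1-yl]oxy}silane | CC(C)=CCC/C(C)=C/CC/C(C)=C/CC[C@@]1(C)O[C@H]1C[C@H](OOC(C)(C)OC)[C@H](C)CO[Si](C(C)C)(C(C)C)C(C)C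
F6 | step 12 | triisopropyl{[(2R,3S,5S,6R,9E,13E)-5,6-epoxy-3-hydroperoxy-2,6,10,14,18-pentamethylnonadeca-9,13,17-trien-1-yl]oxy}silane | CC(C)=CCC/C(C)=C/CC/C(C)=C/CC[C@@]1(C)O[C@H]1C[C@H](OO)[C@H](C)CO[Si](C(C)C)(C(C)C)C(C)C
F7 | step 12 | {(2R)-2-[(3S,5S,6S)-5-hydroxy-6-methyl-6-[(3E,7E)-4,8,12-trimethyltrideca-3,7,11-trien-1-yl]-1,2-dioxan-3-yl]propoxy}triisopropylsilane | CC(C)=CCC/C(C)=C/CC/C(C)=C/CC[C@@]1(C)[C@@H](O)C[C@@H]([C@H](C)CO[Si](C(C)C)(C(C)C)C(C)C)OO1
F8 | step 12 | O-{(3S,5S,6S)-6-methyl-3-[(2R)-1-[(triisopropylsilyl)oxy]propan-2-yl]-6-[(3E,7E)-4,8,12-trimethyltrideca-3,7,11-trien-1-yl]-1,2-dioxan-5-yl} 1H-imidazole-1-carbothioate | CC(C)=CCC/C(C)=C/CC/C(C)=C/CC[C@@]1(C)[C@@H](OC(=S)n2ccnc2)C[C@@H]([C@H](C)CO[Si](C(C)C)(C(C)C)C(C)C)OO1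
F9 | step 13 | {(2R)-2-[(3S,5S,6S)-6-methyl-5-(phenylselanyl)-6-[(3E,7E)-4,8,12-trimethyltrideca-3,7,11-trien-1-yl]-1,2-dioxan-3-yl]propoxy}triisopropylsilane | CC(C)=CCC/C(C)=C/CC/C(C)=C/CC[C@@]1(C)[C@@H]([Se]c2ccccc2)C[C@@H]([C@H](C)CO[Si](C(C)C)(C(C)C)C(C)C)OO1
F10 | step 13 | selenoxide of F9, {(2R)-2-[(3S,5S,6S)-6-methyl-5-(phenylseleninyl)-6-[(3E,7E)-4,8,12-trimethyltrideca-3,7,11-trien-1-yl]-1,2-dioxan-3-yl]propoxy}triisopropylsilane | CC(C)=CCC/C(C)=C/CC/C(C)=C/CC[C@@]1(C)[C@@H]([Se](=O)c2ccccc2)C[C@@H]([C@H](C)CO[Si](C(C)C)(C(C)C)C(C)C)OO1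
F11 | step 13 | {(2R)-2-[(3S,6S)-6-methyl-6-[(3E,7E)-4,8,12-trimethyltrideca-3,7,11-trien-1-yl]-3,6-dihydro-1,2-dioxin-3-yl]propoxy}triisopropylsilane | CC(C)=CCC/C(C)=C/CC/C(C)=C/CC[C@@]1(C)C=C[C@@H]([C@H](C)CO[Si](C(C)C)(C(C)C)C(C)C)OO1
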